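One molecule of reagent cannot be spent on two molecules of substrate, so I counted this flask by what had to be left of each.

left-handed substrate 0.50 M; reagent 1.50 M; free catalyst 5.0 mM; racemization catalyst 60 mM; right-handed substrate 0.50 M; time 15 d

    reagent → decomposition product (k1 = 2.5 × 10⁻⁵ h⁻¹)
    reagent + free catalyst + right-handed substrate → free catalyst + right-handed product (k2 = 46 L² mol⁻² h⁻¹)
    left-handed substrate + racemization catalyst ⇌ right-handed substrate + racemization catalyst, rate k3*[racemization catalyst]*[left-handed substrate] forward; the back reaction follows from the equilibrium constant (k3 = 1.3 L mol⁻¹ h⁻¹)
    reagent + free catalyst + left-handed substrate → free catalyst + left-handed product (k4 = 100 L² mol⁻² h⁻¹)
    left-handed product ⇌ right-handed product (k5 = 0.014 h⁻¹)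

1. why nothing more happens at 15 d, or that something still does (all of the left-handed substrate has reacted / no working catalyst is left / it is still moving / forward and back rates have come level / the reagent has run out first)
2. how much of the left-handed substrate and right-handed substrate together has reacted by 15 d
3. how much left-handed product there is at 15 d, in percent of the left-handed substrate and right-handed substrate together charged
4. how much right-handed product there is at 15 d, in percent of the left-handed substrate and right-handed substrate together charged

Set against the left-handed substrate, which has the larger rate constant, this flask and its neighbour with 0.60 M of reagent look nearly the same: 3.00 equivalents here and 1.20 equiv there, both above one. But the right-handed substrate consumes reagent too, so I set the reagent against both hands and wrote E = 1.50, the cover, meaning reagent charged per substrate charged, both hands together. With decomposition negligible and time enough, E above one leaves a fraction of one minus one over E of the reagent, while E below one leaves a fraction of one minus E of the substrates.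

Decomposition was negligible here, because its half-life of 1200 d is long against the 15 d of the run. In this flask the reagent, decomposition apart, stays above 33.3% of its charge until the substrates are gone, so I treated the right-handed substrate as pseudo-first-order, halving every 0.251 d or faster. That gives about 59.8 halvings, which leaves too little to weigh. The relaxation half-life of the two products, 1.03 d, is also short against the run, so their imbalance halves about 14.6 times and each product should hold half of the charge. I expected the neighbour to end differently because its reagent is the limiting reagent, charged below both substrates together.

The forecast gave all of the left-handed substrate has reacted, with 100% reacted, 50% left-handed product and 50% right-handed product, on the ground that “reagent is in excess and barely decomposes”.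

The simulation of this flask gave all of the left-handed substrate has reacted, with 100% reacted and 50.0% and 50.0% of the two products, and 33% of the reagent stood at 15.0 d, where one minus one over E gives 33.3%. For the neighbouring flask with 0.60 M of reagent, E drops to 0.600, so one minus E leaves 40.0% of both substrates together. That neighbour ended at 15.0 d with 0% of its reagent, 20.0% left-handed and 20.0% right-handed substrate, and 30.0% left-handed and 30.0% right-handed product.

(The rate constants are made up; the result is computed.)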